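**Plan**

- Retrosynthesis: cut C4–C4a of the pyranone (aryllithium acylation by an ester). Then take ring B apart at C1'–C2', C3'–C4' and C4'–C5' into a 2-substituted cyclobutenone and 1-methoxy-5-methylhex-4-en-1-yne. Then cut the bond from C3 to the four-membered ring (aldol) and the O1–C2 ether.
- Enabling feature: ring B carries C1' (bonded to C3), C2'–OMe, C3'–prenyl and C4'–OH on four neighbouring carbons, with C5' and C6' unsubstituted. This is the 4-substituted 3-alkoxy-2-alkylphenol that a cyclobutenone/alkoxyalkyne benzannulation delivers.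
- Forward: ring A (phloroglucinol, prenylated and brominated) is etherified with bromopyruvate; C3 is set by a copper–bisoxazoline Mukaiyama aldol with an α-selenenyl cyclobutanone enolsilane; selenoxide elimination unveils the cyclobutenone; benzannulation builds ring B; bromine–lithium exchange onto the ester closes ring C; one acidic deprotection finishes.
- Selenium is put on the ring carbon before the aldol because a cyclobutanone can eliminate towards either α-carbon. With selenium on the substituted carbon, only the 2-substituted cyclobutenone can form.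
- Stereochemistry: the single stereocentre (C3, R) comes from si-face addition to the copper-bound keto ester under the (S,S)-ligand; it is fully substituted and a spectator afterwards.

Key step: step 13

Assumption: keto ester 10 is taken to bind copper through its two carbonyl oxygens as pyruvate esters do, so the facial sense known for pyruvates with the (S,S)-ligand is carried over.

Abbreviations in step names: ArA = 2-bromo-3,5-bis(methoxymethoxy)-4-(3-methylbut-2-en-1-yl)phenyl (ring A); prenyl = 3-methylbut-2-en-1-yl. Full names stand in the compound list.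

**Route**

Step 1
Reactants: 1 phloroglucinol
Product: 2 3,5-bis(methoxymethoxy)phenol
Conditions: MOMCl (2.0 equiv), i-Pr2NEt, CH2Cl2–DMF, 0 °C → rt
Reagents that add atoms: chloromethyl methyl ether, COCCl
Why: O-alkylation of the phenol by the chloromethyl ether (acetal formation) on a threefold-symmetric substrate, so only the degree of alkylation needs control and the bis-ether should be separable from recyclable mono- and tris-ethers.

Step 2
Reactants: 2 3,5-bis(methoxymethoxy)phenol
Product: 3 [3,5-bis(methoxymethoxy)phenoxy]tri(propan-2-yl)silane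
Conditions: i-Pr3SiCl, imidazole, DMF, rt
Reagents that add atoms: chlorotri(propan-2-yl)silane, CC(C)[Si](Cl)(C(C)C)C(C)C
Why: Standard phenol silylation; the bulky silyl ether resists butyllithium and is a poor directing group, which leaves the position between the two acetal ethers as the metalation site.

Step 3
Reactants: 3 [3,5-bis(methoxymethoxy)phenoxy]tri(propan-2-yl)silane; 4 prenyl bromide
Product: 6 [3,5-bis(methoxymethoxy)-4-prenylphenoxy]tri(propan-2-yl)silane, via aryllithium 5 (not isolated)
Conditions: n-BuLi, THF, 0 °C; then CuBr·SMe2 (20 mol%), 4, −78 → 0 °C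
Reagents that add atoms: none
Why: Directed ortho-metalation at the carbon flanked by both methoxymethyl ethers, followed by copper-catalysed SN2 allylation at the primary carbon of the allylic bromide.

Step 4
Reactants: 6 [3,5-bis(methoxymethoxy)-4-prenylphenoxy]tri(propan-2-yl)silane
Product: 7 3,5-bis(methoxymethoxy)-4-prenylphenol
Conditions: Bu4NF, AcOH, THF, 0 °C
Reagents that add atoms: none
Why: Fluoride cleavage of an aryl silyl ether, to which the acetal ethers and the alkene are inert.

Step 5
Reactants: 7 3,5-bis(methoxymethoxy)-4-prenylphenol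
Product: 8 2-bromo-3,5-bis(methoxymethoxy)-4-prenylphenol
Conditions: N-bromosuccinimide (1.0 equiv), i-Pr2NH (10 mol%), CH2Cl2, −78 °C
Reagents that add atoms: N-bromosuccinimide, O=C1CCC(=O)N1Br
Why: Electrophilic aromatic bromination ortho to the free hydroxyl (amine-mediated ortho-bromination of phenols); the para position is blocked, the two ortho positions are equivalent by symmetry, and the trioxygenated ring should react far faster at low temperature than the trisubstituted alkene.

Step 6
Reactants: 8 2-bromo-3,5-bis(methoxymethoxy)-4-prenylphenol; 9 ethyl bromopyruvate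
Product: 10 ethyl 3-(ArA-oxy)-2-oxopropanoate
Conditions: K2CO3, acetone, 0 °C → rt; product dried azeotropically before use
Reagents that add atoms: none
Why: Williamson ether synthesis by SN2 displacement at the activated α-bromo ketone.

Step 7
Reactants: 11 cyclobutanone
Product: 12 2-(phenylselanyl)cyclobutan-1-one
Conditions: PhSeCl, EtOAc, rt, 11 in excess
Reagents that add atoms: benzeneselenenyl chloride, Cl[Se]c1ccccc1
Why: α-Selenenylation of a ketone through its enol, with excess ketone limiting double selenenylation.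

Step 8
Reactants: 12 2-(phenylselanyl)cyclobutan-1-one
Product: 13 trimethyl{[2-(phenylselanyl)cyclobut-1-en-1-yl]oxy}silane
Conditions: Me3SiOTf, Et3N, CH2Cl2, 0 °C
Reagents that add atoms: trimethylsilyl trifluoromethanesulfonate, C[Si](C)(C)OS(=O)(=O)C(F)(F)F
Why: Soft enolisation with O-silylation; the selenium-bearing α-hydrogen is the more acidic and the heteroatom-substituted enol ether the more stable, so the double bond should form towards selenium.

Step 9
Reactants: 10 ethyl 3-(ArA-oxy)-2-oxopropanoate; 13 trimethyl{[2-(phenylselanyl)cyclobut-1-en-1-yl]oxy}silane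
Product: 15 ethyl (2R)-3-(ArA-oxy)-2-hydroxy-2-[2-oxo-1-(phenylselanyl)cyclobutyl]propanoate, via trimethylsilyl ether 14 (not isolated)
Conditions: Cu(OTf)2 (10 mol%), 2,2'-(propane-2,2-diyl)bis[(4S)-4-tert-butyl-4,5-dihydro-1,3-oxazole] (11 mol%), THF, −78 °C; then 1 M HCl, THF, 0 °C
Reagents that add atoms: none
Why: Mukaiyama aldol addition of an enolsilane to an α-keto ester held as a five-membered chelate on divalent copper (bisoxazoline–copper catalysis as established for pyruvate esters); the tert-butyl groups of the (S,S)-ligand shield the re face of the ketone, so the enolsilane should add to the si face and set the carbinol carbon (the future C3) as R, while the selenium-bearing ring carbon forms as an epimer mixture that is erased in step 11.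

Step 10
Reactants: 15 ethyl (2R)-3-(ArA-oxy)-2-hydroxy-2-[2-oxo-1-(phenylselanyl)cyclobutyl]propanoate
Product: 16 ethyl (2R)-3-(ArA-oxy)-2-[2-oxo-1-(phenylselanyl)cyclobutyl]-2-[(triethylsilyl)oxy]propanoate
Conditions: Et3SiOTf, 2,6-lutidine, CH2Cl2, −78 → 0 °C
Reagents that add atoms: triethylsilyl trifluoromethanesulfonate, CC[Si](CC)(CC)OS(=O)(=O)C(F)(F)F
Why: Silylation of a hindered tertiary alcohol with a silyl triflate, which blocks retro-aldol cleavage and later capture of the ketene by the hydroxyl.

Step 11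
Reactants: 16 ethyl (2R)-3-(ArA-oxy)-2-[2-oxo-1-(phenylselanyl)cyclobutyl]-2-[(triethylsilyl)oxy]propanoate
Product: 18 ethyl (2R)-3-(ArA-oxy)-2-(4-oxocyclobut-1-en-1-yl)-2-[(triethylsilyl)oxy]propanoate, via selenoxide 17 (not isolated)
Conditions: mCPBA (1.0 equiv), CH2Cl2, −78 °C; then pyridine, −78 → 0 °C
Reagents that add atoms: none
Why: Chemoselective oxidation at selenium followed by syn-elimination of the selenoxide (selenoxide elimination); the selenium-bearing carbon has β-hydrogens only on the ring methylene, so the alkene can form only on the substituted side, which a kinetic selenenylation of a plain aldol adduct (at the unsubstituted α-carbon) could not guarantee.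

Step 12
Reactants: 19 chloroacetaldehyde dimethyl acetal; 4 prenyl bromide
Product: 21 1-methoxy-5-methylhex-4-en-1-yne, via lithium methoxyacetylide 20 (not isolated)
Conditions: Et2NH, n-BuLi (3.0 equiv each), THF, 0 °C; then 4, DMPU, −78 °C → rt
Reagents that add atoms: none
Why: Twofold base-induced elimination (of HCl and methanol) from the chloroacetal gives the lithium alkoxyacetylide, which is C-alkylated by SN2 at the primary carbon of the allylic bromide; no excess amide base remains to isomerise the skipped enyne.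

Step 13
Reactants: 18 ethyl (2R)-3-(ArA-oxy)-2-(4-oxocyclobut-1-en-1-yl)-2-[(triethylsilyl)oxy]propanoate; 21 1-methoxy-5-methylhex-4-en-1-yne
Product: 26 ethyl (2R)-3-(ArA-oxy)-2-(4-hydroxy-2-methoxy-3-prenylphenyl)-2-[(triethylsilyl)oxy]propanoate, via vinylketene 22 (not isolated), via vinylcyclobutenone 23 (not isolated), via dienylketene 24 (not isolated), via cyclohexadienone 25 (not isolated)
Conditions: 21 (3 equiv), toluene, degassed, sealed tube, 80 → 110 °C
Reagents that add atoms: none
Why: Heating should open 18 in a conrotatory four-electron electrocyclic reaction to vinylketene 22, whose ketene C=C adds the ynol ether in a [2+2] cycloaddition to give 23; a second four-electron opening gives dienylketene 24, and a disrotatory six-electron electrocyclisation gives cyclohexadienone 25, which tautomerises to the phenol. The closest known reaction type is the Danheiser benzannulation of cyclobutenones with 1-alkoxyalkynes to 3-alkoxy-2-alkylphenols. Ring B closes by the 6π electrocyclisation that forms C4'–C5', after the cycloaddition has formed C3'–C4' and C1'–C2'. No stereocentre is created, and the silylated C3 carbinol has no α-hydrogen and no ionisable bond under neutral thermal conditions, so it should pass through unchanged. The step needs regioselectivity in the ketene–alkyne cycloaddition: the electrophilic ketene carbon bonds to the nucleophilic alkyne carbon β to methoxy, which places prenyl at C3' between hydroxyl and methoxyl, and the position of the substituent at C2 of the cyclobutenone places the carbinol para to the new hydroxyl. The excess of electron-rich alkyne should outcompete the prenyl alkenes and the product phenol for the ketene.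

Step 14
Reactants: 26 ethyl (2R)-3-(ArA-oxy)-2-(4-hydroxy-2-methoxy-3-prenylphenyl)-2-[(triethylsilyl)oxy]propanoate
Product: 29 (3R)-3-(4-hydroxy-2-methoxy-3-prenylphenyl)-5,7-bis(methoxymethoxy)-6-prenyl-3-[(triethylsilyl)oxy]chroman-4-one, via aryllithium 27 (not isolated), via lithium hemiketalate 28 (not isolated)
Conditions: t-BuLi (3.1 equiv), THF, −78 °C; then AcOH
Reagents that add atoms: none
Why: Parham cyclisation: after deprotonation of the phenol, bromine–lithium exchange at −78 °C is faster than attack of the alkyllithium on the hindered ester, and the aryllithium acylates intramolecularly to close the six-membered ring C at C4–C4a; C3 carries no hydrogen and cannot epimerise.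

Step 15
Reactants: 29 (3R)-3-(4-hydroxy-2-methoxy-3-prenylphenyl)-5,7-bis(methoxymethoxy)-6-prenyl-3-[(triethylsilyl)oxy]chroman-4-one
Product: 30 (3R)-3,5,7-trihydroxy-3-(4-hydroxy-2-methoxy-3-prenylphenyl)-6-prenylchroman-4-one
Conditions: 3 M HCl (aq), MeOH, 40 °C
Reagents that add atoms: none
Why: Acid-catalysed acetal exchange (methoxymethyl ether cleavage) and methanolysis of the silyl ether under mild protic conditions, which should leave the prenyl groups uncyclised and the tertiary α-ketol intact.

**Compound list**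

1 | phloroglucinol (benzene-1,3,5-triol) | Oc1cc(O)cc(O)c1 | starting material
2 | 3,5-bis(methoxymethoxy)phenol | Oc1cc(OCOC)cc(OCOC)c1 | intermediate
3 | [3,5-bis(methoxymethoxy)phenoxy]tri(propan-2-yl)silane | CC(C)[Si](Oc1cc(OCOC)cc(OCOC)c1)(C(C)C)C(C)C | intermediate
4 | prenyl bromide (1-bromo-3-methylbut-2-ene) | CC(C)=CCBr | starting material
5 | {2,6-bis(methoxymethoxy)-4-[(triisopropylsilyl)oxy]phenyl}lithium | [Li]c1c(OCOC)cc(O[Si](C(C)C)(C(C)C)C(C)C)cc1OCOC | intermediate
6 | [3,5-bis(methoxymethoxy)-4-(3-methylbut-2-en-1-yl)phenoxy]tri(propan-2-yl)silane | CC(C)=CCc1c(OCOC)cc(O[Si](C(C)C)(C(C)C)C(C)C)cc1OCOC | intermediate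
7 | 3,5-bis(methoxymethoxy)-4-(3-methylbut-2-en-1-yl)phenol | CC(C)=CCc1c(OCOC)cc(O)cc1OCOC | intermediate
8 | 2-bromo-3,5-bis(methoxymethoxy)-4-(3-methylbut-2-en-1-yl)phenol | CC(C)=CCc1c(OCOC)cc(O)c(Br)c1OCOC | intermediate
9 | ethyl bromopyruvate (ethyl 3-bromo-2-oxopropanoate) | CCOC(=O)C(=O)CBr | starting material
10 | ethyl 3-[2-bromo-3,5-bis(methoxymethoxy)-4-(3-methylbut-2-en-1-yl)phenoxy]-2-oxopropanoate | CCOC(=O)C(=O)COc1cc(OCOC)c(CC=C(C)C)c(OCOC)c1Br | intermediate
11 | cyclobutanone | O=C1CCC1 | starting material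
12 | 2-(phenylselanyl)cyclobutan-1-one (racemic) | O=C1CCC1[Se]c1ccccc1 | intermediate
13 | trimethyl{[2-(phenylselanyl)cyclobut-1-en-1-yl]oxy}silane | C[Si](C)(C)OC1=C([Se]c2ccccc2)CC1 | intermediate
14 | ethyl (2R)-3-[2-bromo-3,5-bis(methoxymethoxy)-4-(3-methylbut-2-en-1-yl)phenoxy]-2-[2-oxo-1-(phenylselanyl)cyclobutyl]-2-[(trimethylsilyl)oxy]propanoate (both epimers at the selenium-bearing ring carbon) | O=C1CCC1([Se]c2ccccc2)[C@@](C(=O)OCC)(O[Si](C)(C)C)COc3cc(OCOC)c(CC=C(C)C)c(OCOC)c3Br | intermediate
15 | ethyl (2R)-3-[2-bromo-3,5-bis(methoxymethoxy)-4-(3-methylbut-2-en-1-yl)phenoxy]-2-hydroxy-2-[2-oxo-1-(phenylselanyl)cyclobutyl]propanoate (both epimers at the selenium-bearing ring carbon) | O=C1CCC1([Se]c2ccccc2)[C@@](C(=O)OCC)(O)COc3cc(OCOC)c(CC=C(C)C)c(OCOC)c3Br | intermediate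
16 | ethyl (2R)-3-[2-bromo-3,5-bis(methoxymethoxy)-4-(3-methylbut-2-en-1-yl)phenoxy]-2-[2-oxo-1-(phenylselanyl)cyclobutyl]-2-[(triethylsilyl)oxy]propanoate (both epimers at the selenium-bearing ring carbon) | O=C1CCC1([Se]c2ccccc2)[C@@](C(=O)OCC)(O[Si](CC)(CC)CC)COc3cc(OCOC)c(CC=C(C)C)c(OCOC)c3Br | intermediate
17 | ethyl (2R)-3-[2-bromo-3,5-bis(methoxymethoxy)-4-(3-methylbut-2-en-1-yl)phenoxy]-2-[2-oxo-1-(phenylseleninyl)cyclobutyl]-2-[(triethylsilyl)oxy]propanoate (selenoxide, isomer mixture at ring carbon and selenium) | O=C1CCC1([Se](=O)c2ccccc2)[C@@](C(=O)OCC)(O[Si](CC)(CC)CC)COc3cc(OCOC)c(CC=C(C)C)c(OCOC)c3Br | intermediate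
18 | ethyl (2R)-3-[2-bromo-3,5-bis(methoxymethoxy)-4-(3-methylbut-2-en-1-yl)phenoxy]-2-(4-oxocyclobut-1-en-1-yl)-2-[(triethylsilyl)oxy]propanoate | O=C1CC=C1[C@@](C(=O)OCC)(O[Si](CC)(CC)CC)COc2cc(OCOC)c(CC=C(C)C)c(OCOC)c2Br | intermediate
19 | chloroacetaldehyde dimethyl acetal (2-chloro-1,1-dimethoxyethane) | COC(CCl)OC | starting material
20 | lithium methoxyacetylide ((methoxyethynyl)lithium) | [Li]C#COC | intermediate
21 | 1-methoxy-5-methylhex-4-en-1-yne | COC#CCC=C(C)C | intermediate
22 | ethyl (2R)-3-[2-bromo-3,5-bis(methoxymethoxy)-4-(3-methylbut-2-en-1-yl)phenoxy]-2-(1-oxobuta-1,3-dien-2-yl)-2-[(triethylsilyl)oxy]propanoate (vinylketene) | O=C=C(C=C)[C@@](C(=O)OCC)(O[Si](CC)(CC)CC)COc2cc(OCOC)c(CC=C(C)C)c(OCOC)c2Br | intermediate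
23 | ethyl (2R)-3-[2-bromo-3,5-bis(methoxymethoxy)-4-(3-methylbut-2-en-1-yl)phenoxy]-2-[1-ethenyl-2-methoxy-3-(3-methylbut-2-en-1-yl)-4-oxocyclobut-2-en-1-yl]-2-[(triethylsilyl)oxy]propanoate (both epimers at the ring carbon) | O=C1C(CC=C(C)C)=C(OC)C1(C=C)[C@@](C(=O)OCC)(O[Si](CC)(CC)CC)COc2cc(OCOC)c(CC=C(C)C)c(OCOC)c2Br | intermediate
24 | ethyl (2R,3Z)-2-{[2-bromo-3,5-bis(methoxymethoxy)-4-(3-methylbut-2-en-1-yl)phenoxy]methyl}-3-ethenyl-4-methoxy-5-(3-methylbut-2-en-1-yl)-6-oxo-2-[(triethylsilyl)oxy]hexa-3,5-dienoate (dienylketene) | O=C=C(CC=C(C)C)/C(OC)=C(\C=C)[C@@](C(=O)OCC)(O[Si](CC)(CC)CC)COc2cc(OCOC)c(CC=C(C)C)c(OCOC)c2Br | intermediate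
25 | ethyl (2R)-3-[2-bromo-3,5-bis(methoxymethoxy)-4-(3-methylbut-2-en-1-yl)phenoxy]-2-[6-methoxy-5-(3-methylbut-2-en-1-yl)-4-oxocyclohexa-1,5-dien-1-yl]-2-[(triethylsilyl)oxy]propanoate (keto tautomer of 26) | O=C1CC=C(C(OC)=C1CC=C(C)C)[C@@](C(=O)OCC)(O[Si](CC)(CC)CC)COc2cc(OCOC)c(CC=C(C)C)c(OCOC)c2Br | intermediate
26 | ethyl (2R)-3-[2-bromo-3,5-bis(methoxymethoxy)-4-(3-methylbut-2-en-1-yl)phenoxy]-2-[4-hydroxy-2-methoxy-3-(3-methylbut-2-en-1-yl)phenyl]-2-[(triethylsilyl)oxy]propanoate | COc1c([C@@](C(=O)OCC)(O[Si](CC)(CC)CC)COc2cc(OCOC)c(CC=C(C)C)c(OCOC)c2Br)ccc(O)c1CC=C(C)C | intermediate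
27 | dilithio derivative of 26: lithium phenoxide at O4' and aryllithium in place of the ring A bromine | COc1c([C@@](C(=O)OCC)(O[Si](CC)(CC)CC)COc2cc(OCOC)c(CC=C(C)C)c(OCOC)c2[Li])ccc(O[Li])c1CC=C(C)C | intermediate
28 | dilithium salt of the (3R)-4-ethoxy-4-hydroxychromane adduct (C4 hemiketal alkoxide and 4'-phenoxide, both epimers at C4) | COc1c([C@@]2(O[Si](CC)(CC)CC)COc3cc(OCOC)c(CC=C(C)C)c(OCOC)c3C2(O[Li])OCC)ccc(O[Li])c1CC=C(C)C | intermediate
29 | (3R)-3-[4-hydroxy-2-methoxy-3-(3-methylbut-2-en-1-yl)phenyl]-5,7-bis(methoxymethoxy)-6-(3-methylbut-2-en-1-yl)-3-[(triethylsilyl)oxy]-2,3-dihydro-4H-chromen-4-one | COc1c([C@@]2(O[Si](CC)(CC)CC)COc3cc(OCOC)c(CC=C(C)C)c(OCOC)c3C2=O)ccc(O)c1CC=C(C)C | intermediate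
30 | (3R)-3,5,7-trihydroxy-3-[4-hydroxy-2-methoxy-3-(3-methylbut-2-en-1-yl)phenyl]-6-(3-methylbut-2-en-1-yl)-2,3-dihydro-4H-chromen-4-one | COc1c([C@@]2(O)COc3cc(O)c(CC=C(C)C)c(O)c3C2=O)ccc(O)c1CC=C(C)C | target

**Step count**

Total: 15 steps. Longest linear sequence: 12 steps (steps 1–6, 9–11, 13–15); steps 7–8 and step 12 are side branches.

**Steps most likely to fail**

1. Step 9. Bond formation between two fully substituted carbons may stall. The Lewis acid may desilylate the enolsilane or strip selenium before addition. Competing coordination of copper by the aryloxy oxygen may erode facial control.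
Fallback, from 10 back to 18: replace the Lewis-acid aldol by nucleophilic amine catalysis. Cyclobut-2-en-1-one F1 would be generated from 3-bromocyclobutanone with Bu3N and coupled with 10 in a Morita–Baylis–Hillman reaction under a chiral bifunctional amine such as β-isocupreidine or α-isocupreine. The amine adds at the β-carbon of the enone, and the resulting enolate, which carries a hydrogen and is far less congested, attacks the keto group. Reversible re-addition of the amine should funnel any double-bond isomer to the less electrophilic 2-substituted enone. The sense of induction would have to be secured with the appropriate pseudo-enantiomeric catalyst. This would give ethyl (2R)-3-(ArA-oxy)-2-hydroxy-2-(4-oxocyclobut-1-en-1-yl)propanoate F2. Silylation with Et3SiOTf and 2,6-lutidine then returns 18.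

2. Step 13. Thermal opening of 18 may need temperatures at which vinylketene 22 is lost by dimerisation or by acylating the product phenol before its hindered α-carbon engages the ynol ether.
Fallback, from 10 back to 26: generate the same vinylketene photochemically at ambient temperature from a diazo ketone. The same copper–bisoxazoline aldol of 10 with commercial 2-(trimethylsilyloxy)buta-1,3-diene, an unhindered enolsilane, would give the trimethylsilyl ether F3 and, after acidic work-up, ethyl (2R)-2-[(ArA-oxy)methyl]-2-hydroxy-4-oxohex-5-enoate F4. Et3SiOTf and 2,6-lutidine would give the triethylsilyl ether F5. Detrifluoroacetylative diazo transfer would follow: LiN(SiMe3)2 and CF3CO2CH2CF3 at −78 °C to the trifluoroacetyl diketone F6, then MsN3 and Et3N to the α'-diazo enone F7. Irradiation of F7 at 300 nm in the presence of 21 should trigger a Wolff rearrangement with vinyl migration to give 22. This then follows the same course through 23, 24 and 25 to 26 on gentle warming.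

3. Step 6. Under basic conditions the bromopyruvate and the product keto ester may enolise and self-condense, or the hindered phenoxide may add to the ketone instead of displacing bromide.
Fallback, from 8 back to 10: install the three-carbon unit at the alcohol oxidation level. Opening of ethyl oxirane-2-carboxylate at C3 by the phenoxide of 8 (Cs2CO3, DMF, 60 °C) would give ethyl 3-(ArA-oxy)-2-hydroxypropanoate F8 as the racemate. Dess–Martin oxidation would return 10, the stereocentre of F8 being removed.

**Further compounds**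

F1 | step 9 | cyclobut-2-en-1-one | O=C1CC=C1
F2 | step 9 | ethyl (2R)-3-[2-bromo-3,5-bis(methoxymethoxy)-4-(3-methylbut-2-en-1-yl)phenoxy]-2-hydroxy-2-(4-oxocyclobut-1-en-1-yl)propanoate | O=C1CC=C1[C@@](C(=O)OCC)(O)COc2cc(OCOC)c(CC=C(C)C)c(OCOC)c2Br
F3 | step 13 | ethyl (2R)-2-{[2-bromo-3,5-bis(methoxymethoxy)-4-(3-methylbut-2-en-1-yl)phenoxy]methyl}-4-oxo-2-[(trimethylsilyl)oxy]hex-5-enoate | C=CC(=O)C[C@@](C(=O)OCC)(O[Si](C)(C)C)COc1cc(OCOC)c(CC=C(C)C)c(OCOC)c1Br
F4 | step 13 | ethyl (2R)-2-{[2-bromo-3,5-bis(methoxymethoxy)-4-(3-methylbut-2-en-1-yl)phenoxy]methyl}-2-hydroxy-4-oxohex-5-enoate | C=CC(=O)C[C@@](C(=O)OCC)(O)COc1cc(OCOC)c(CC=C(C)C)c(OCOC)c1Br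
F5 | step 13 | ethyl (2R)-2-{[2-bromo-3,5-bis(methoxymethoxy)-4-(3-methylbut-2-en-1-yl)phenoxy]methyl}-4-oxo-2-[(triethylsilyl)oxy]hex-5-enoate | C=CC(=O)C[C@@](C(=O)OCC)(O[Si](CC)(CC)CC)COc1cc(OCOC)c(CC=C(C)C)c(OCOC)c1Br
F6 | step 13 | ethyl (2R)-2-{[2-bromo-3,5-bis(methoxymethoxy)-4-(3-methylbut-2-en-1-yl)phenoxy]methyl}-4-oxo-2-[(triethylsilyl)oxy]-3-(trifluoroacetyl)hex-5-enoate (both epimers at C3) | C=CC(=O)C(C(=O)C(F)(F)F)[C@@](C(=O)OCC)(O[Si](CC)(CC)CC)COc1cc(OCOC)c(CC=C(C)C)c(OCOC)c1Br
F7 | step 13 | ethyl (2R)-2-{[2-bromo-3,5-bis(methoxymethoxy)-4-(3-methylbut-2-en-1-yl)phenoxy]methyl}-3-diazo-4-oxo-2-[(triethylsilyl)oxy]hex-5-enoate | C=CC(=O)C(=[N+]=[N-])[C@@](C(=O)OCC)(O[Si](CC)(CC)CC)COc1cc(OCOC)c(CC=C(C)C)c(OCOC)c1Br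
F8 | step 6 | ethyl 3-[2-bromo-3,5-bis(methoxymethoxy)-4-(3-methylbut-2-en-1-yl)phenoxy]-2-hydroxypropanoate (racemic) | CCOC(=O)C(O)COc1cc(OCOC)c(CC=C(C)C)c(OCOC)c1Br
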